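All runs were generated by integration for substances that don't exist; the scatter is artificial.

In a closed flask of constant volume, D and E add up to the charge, so the D lost is the monomer in chains, and the readings give the numerator of the average without any count of chains.

| flask | D | L | remark | time |
|---|---|---|---|---|
| north-east | 2 M | 0.5 mol% | run made earlier |  |
| south | 2 M | 2 mol% | run made earlier |  |
| flask | 2.0 M | 1 mol% |  | 8.0 d |

- north-east (time / d: E / %, D / %): 0.417: 0, 100; 1.25: 0, 99; 2.50: 2, 94; 3.00: 6, 94; 5.00: 12, 91; 6.00: 15, 81; 8.00: 20, 79
- south (time / d: E / %, D / %): 0.625: 2, 98; 1.04: 5, 96; 1.67: 6, 96; 2.50: 9, 91; 3.00: 9, 85; 5.00: 26, 74; 8.00: 42, 56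

(readings scatter by 1.5 percentage points)

- whether the average number of monomer units in a chain (chains begun, living or dead) reaches 60 by 8.0 d (no / yes)
- average number of monomer units in a chain (chains begun, living or dead) at 8.0 d

- the average divides the monomer in chains by the number of chains begun, living and dead together
- the earlier runs do not show the number of chains; that part of a forecast is a guess

What do the runs give at 8.00 d? D reads 79% in the north-east run and 56% in the south run, which are first-order losses (minus the logarithm of D left) of 0.236 and 0.580, as readings with their scatter.

And at this flask's loading? Its 1 mol% is the geometric middle of 0.5 mol% and 2 mol%, so I take the geometric mean of the losses, 0.370, and that gives my estimate of 30.9% of the D reacted in this flask.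

What is the average, then? Dividing conversion by loading gives 30.9. This floor length, monomer units per L charged, is the average if every L has begun one chain.

That is less than 60, so is the answer no? Not if some L has begun nothing: the average is the floor length divided by the share of L that has begun chains, so it reaches 60 with that share under 51.5%.

And the share? The runs do not show it. The north-east run still reads 0% E at 1.25 d, a slow start, so I guess yes and give no length.

The forecast says yes and 100, on this ground: “If about 30% of L has begun chains, the average is about 100.”

The flask gives yes and 77.3, and it reaches 60 at 3.79 d.

    D + Z → Q + E (k = 0.00450 M⁻¹ h⁻¹)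
    D + Q → E + Q, rate k2*[Q]*[D] (k = 1.10 M⁻¹ h⁻¹)
    L ⇌ Z (K = 0.810, k = 0.0170 h⁻¹)
    2 Q → G (k = 4.60 M⁻¹ h⁻¹)

At 8.00 d the flask uses D by D + Q at 97 times the rate of D + Z (the kinetic chain length), and at 4.43 d that ratio was 91. Its 30.8% E makes a floor length of 30.8, while Q plus twice G is a begun share of 39.8%, under the 51.5% limit; at 80.0 d the same flask has a floor length of 84.3 and a share of 91.5%, an average of 92.1.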